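**Retrosynthetic overview**

- The target (tricyclo[5.3.1.0(1,5)]undecane numbering; ring A = enol-trione ring, ring B = bridging cyclopentanone, ring C = cyclopentane) is opened to a fully aromatic acylphloroglucinol with one (S)-2-(2-hydroxypropan-2-yl)-3,3-dimethylpent-4-enyl chain. One oxidative dearomative radical bicyclisation forms C1–C5 (ring C) and C6–C7 (ring B) together.
- That precursor comes from a 3-substituted dihydrocoumarin: double methyl addition builds CMe2OH and frees the phenol.
- The dihydrocoumarin comes from an ortho-quinone methide of the acylphloroglucinol and 3,3-dimethylpent-4-enal. An enamine-catalysed Michael addition sets the single relay stereocentre, and the lactol is then oxidised.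
- The quinone methide precursor (a benzylic sulfone) comes from 2-methylphloroglucinol and (R)-2-methylbutanoic acid by Friedel–Crafts acylation, then aminomethylation and sulfinate exchange.
- Ring order: ring A is bought as the arene; rings C and B close in the same final operation.

Assumption: (2R)-2-methylbutanoic acid is purchased enantiopure, and the target is handled as the enol tautomer drawn in the given SMILES.

**Step 1**
Reactants: 1 2-methylbenzene-1,3,5-triol; 2 (2R)-2-methylbutanoic acid
Product: 4 (2R)-2-methyl-1-(2,4,6-trihydroxy-3-methylphenyl)butan-1-one, via (2R)-2-methylbutanoyl chloride 3 (not isolated)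
Conditions: (COCl)2, HCONMe2 (cat.), CH2Cl2, 0 °C to rt; then 1, AlCl3 (3.5 equiv), PhNO2/CH2Cl2, 0 °C to rt
Reagents that add atoms: none
Why: Friedel–Crafts C-acylation at one of the two equivalent free ring positions by the acylium ion from 3, which is made without base (no ketene, so the α-stereocentre is kept); the first acyl group deactivates the ring against a second acylation.

**Step 2**
Reactants: 4 (2R)-2-methyl-1-(2,4,6-trihydroxy-3-methylphenyl)butan-1-one
Product: 6 (2R)-2-methyl-1-(2,4,6-trihydroxy-3-methyl-5-{[(4-methylphenyl)sulfonyl]methyl}phenyl)butan-1-one, via Mannich base 5 (not isolated)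
Conditions: N,N-dimethylmethyleneiminium iodide, MeCN, rt; then 4-MeC6H4SO2Na (3 equiv), AcOH, 70 °C
Reagents that add atoms: N,N-dimethylmethyleneiminium iodide (C=[N+](C)C.[I-]); sodium 4-methylbenzenesulfinate (Cc1ccc(cc1)S(=O)[O-].[Na+])
Why: Mannich aminomethylation at the only free ring carbon, then acid-promoted elimination–addition exchange of Me2NH for the soft sulfinate through the quinone methide; no unsubstituted arene is left when the methide is released, so the usual methylene-bridged dimer cannot form.

**Step 3**
Reactants: 7 methyl 3,3-dimethylpent-4-enoate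
Product: 8 3,3-dimethylpent-4-enal
Conditions: iBu2AlH (1.05 equiv), CH2Cl2, −78 °C; MeOH, then aq. potassium sodium tartrate
Reagents that add atoms: none
Why: Partial ester reduction with iBu2AlH stops at the tetrahedral aluminium hemiacetal at −78 °C and gives the aldehyde on hydrolysis; the isolated vinyl group is inert.

**Step 4**
Reactants: 6 (2R)-2-methyl-1-(2,4,6-trihydroxy-3-methyl-5-{[(4-methylphenyl)sulfonyl]methyl}phenyl)butan-1-one; 8 3,3-dimethylpent-4-enal
Product: 11 (3S)-5,7-dihydroxy-8-methyl-6-[(2R)-2-methylbutanoyl]-3-(2-methylbut-3-en-2-yl)-3,4-dihydro-2H-chromen-2-one, via ortho-quinone methide 9 (not isolated), via lactol 10 (not isolated)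
Conditions: 8 (2 equiv), (S)-2-[diphenyl(trimethylsilyloxy)methyl]pyrrolidine (20 mol%), NaHCO3, CH2Cl2, 0 °C to rt; water wash; then Dess–Martin periodinane (1.5 equiv), NaHCO3, CH2Cl2, 0 °C
Reagents that add atoms: none
Why: NaHCO3 expels sulfinate from 6 to give quinone methide 9, and the (E)-enamine of 8 adds to the methide carbon (enamine-catalysed Michael addition to an in situ ortho-quinone methide, formal [4+2]) on the face not shielded by the CPh2(OSiMe3) group, which sets C3 as S in the sense known for enamine Michael additions of linear aldehydes with this catalyst (the R catalyst would give the C3 epimer); hydrolysis gives lactol 10, closed on the oxygen para to the acyl group, and Dess–Martin oxidation of the lactol OH gives the lactone.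

**Step 5**
Reactants: 11 (3S)-5,7-dihydroxy-8-methyl-6-[(2R)-2-methylbutanoyl]-3-(2-methylbut-3-en-2-yl)-3,4-dihydro-2H-chromen-2-one
Product: 12 (2R)-1-{2,4,6-trihydroxy-3-[(2S)-2-(2-hydroxypropan-2-yl)-3,3-dimethylpent-4-en-1-yl]-5-methylphenyl}-2-methylbutan-1-one
Conditions: MeMgBr (8 equiv), CeCl3 (anhydrous, 4 equiv), THF, −40 to 0 °C; then aq. NH4Cl
Reagents that add atoms: methylmagnesium bromide (C[Mg]Br)
Why: Double Grignard addition to the aryl lactone (ester to tertiary alcohol through the methyl ketone) builds CMe2OH and releases the phenol; CeCl3 suppresses α-deprotonation so the S centre is kept, and the aryl ketone is masked in situ as its unreactive magnesium bis(phenoxide) chelate.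

**Step 6**
Reactants: 12 (2R)-1-{2,4,6-trihydroxy-3-[(2S)-2-(2-hydroxypropan-2-yl)-3,3-dimethylpent-4-en-1-yl]-5-methylphenyl}-2-methylbutan-1-one
Product: 13 (1S,3S,5S,7S)-8-hydroxy-3-(2-hydroxypropan-2-yl)-4,4,7-trimethyl-9-[(2R)-2-methylbutanoyl]tricyclo[5.3.1.0(1,5)]undec-8-ene-10,11-dione
Conditions: Mn(OAc)3·2H2O (2.3 equiv), NaOAc (2 equiv), degassed AcOH/MeCN (1:3), 40 °C, 5 mM, argon; then aq. NaHSO3
Reagents that add atoms: none
Why: Proposed new method: Mn(OAc)3 oxidises the chelating β-keto-phenol by one electron to a delocalised radical of the 2-acylcyclohexane-1,3,5-trione type (every ring position is substituted, so it cannot couple productively); its chain-bearing ring carbon adds 5-exo-trig to the internal vinyl carbon (C1–C5, ring C, reversible by re-aromatising β-scission), the primary C6 radical then adds 5-exo to the methyl-bearing ring carbon rather than the more hindered acyl-bearing one (C6–C7, ring B and the bicyclo[3.2.1]octane), and a second Mn(OAc)3 oxidises the resulting captodative radical to the enol-trione; the bulky CMe2OH group sits pseudo-equatorial in the chair-like Beckwith–Houk transition state, so the C5 CH2 forms cis to it, and because that CH2 can only reach the ring carbon on its own face this one centre fixes C1, C5 and C7 (the trans mode would give a separable diastereomer); NaOAc buffering keeps the tertiary alcohol from cyclising onto the phenol; the closest known reactions are Mn(OAc)3 oxidative radical cyclisations of dearomatised prenylated acylphloroglucinols and phenol-oxidation-triggered intramolecular (5+2) cyclisations to cedrane skeletons.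

**Compound list**

1 | 2-methylbenzene-1,3,5-triol | Cc1c(O)cc(O)cc1O | starting material
2 | (2R)-2-methylbutanoic acid | CC[C@@H](C)C(=O)O | starting material
3 | (2R)-2-methylbutanoyl chloride | CC[C@@H](C)C(=O)Cl | intermediate
4 | (2R)-2-methyl-1-(2,4,6-trihydroxy-3-methylphenyl)butan-1-one | CC[C@@H](C)C(=O)c1c(O)c(C)c(O)cc1O | intermediate
5 | (2R)-1-{3-[(dimethylamino)methyl]-2,4,6-trihydroxy-5-methylphenyl}-2-methylbutan-1-one (Mannich base) | CC[C@@H](C)C(=O)c1c(O)c(C)c(O)c(CN(C)C)c1O | intermediate
6 | (2R)-2-methyl-1-(2,4,6-trihydroxy-3-methyl-5-{[(4-methylphenyl)sulfonyl]methyl}phenyl)butan-1-one | CC[C@@H](C)C(=O)c1c(O)c(C)c(O)c(CS(=O)(=O)c2ccc(C)cc2)c1O | intermediate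
7 | methyl 3,3-dimethylpent-4-enoate | COC(=O)CC(C)(C)C=C | starting material
8 | 3,3-dimethylpent-4-enal | O=CCC(C)(C)C=C | intermediate
9 | 3,5-dihydroxy-2-methyl-6-methylidene-4-[(2R)-2-methylbutanoyl]cyclohexa-2,4-dien-1-one (ortho-quinone methide) | CC[C@@H](C)C(=O)C1=C(O)C(=C)C(=O)C(C)=C1O | intermediate
10 | (3S)-8-methyl-6-[(2R)-2-methylbutanoyl]-3-(2-methylbut-3-en-2-yl)-3,4-dihydro-2H-chromene-2,5,7-triol (lactol, both C2 epimers) | CC[C@@H](C)C(=O)c1c(O)c(C)c2OC(O)[C@H](C(C)(C)C=C)Cc2c1O | intermediate
11 | (3S)-5,7-dihydroxy-8-methyl-6-[(2R)-2-methylbutanoyl]-3-(2-methylbut-3-en-2-yl)-3,4-dihydro-2H-chromen-2-one | CC[C@@H](C)C(=O)c1c(O)c(C)c2OC(=O)[C@H](C(C)(C)C=C)Cc2c1O | intermediate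
12 | (2R)-1-{2,4,6-trihydroxy-3-[(2S)-2-(2-hydroxypropan-2-yl)-3,3-dimethylpent-4-en-1-yl]-5-methylphenyl}-2-methylbutan-1-one | CC[C@@H](C)C(=O)c1c(O)c(C)c(O)c(C[C@H](C(C)(C)O)C(C)(C)C=C)c1O | intermediate
13 | (1S,3S,5S,7S)-8-hydroxy-3-(2-hydroxypropan-2-yl)-4,4,7-trimethyl-9-[(2R)-2-methylbutanoyl]tricyclo[5.3.1.0(1,5)]undec-8-ene-10,11-dione | CC[C@@H](C)C(=O)C1=C(O)[C@]2(C)C[C@H]3C(C)(C)[C@@H](C(C)(C)O)C[C@@]3(C1=O)C2=O | target

**Step count**

Total steps: 6. Longest linear sequence: 5 (steps 1, 2, 4, 5, 6, starting from 1).

**Three steps most likely to fail**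

Step 6. The aromatic radical may be too stabilised to add to the vinyl group, the first closure may go 6-endo, or benzylic oxidation to quinone methides may win. The fallback sets out from 12 and returns at 13. Compound 12 is first dearomatised by C-bromination with N-bromosuccinimide (CH2Cl2, −78 °C) to the bromodienone F1. Both rings are then closed by a copper-catalysed atom-transfer radical bicyclisation (CuBr, tris(2-pyridylmethyl)amine, 2,6-lutidine, MeCN, 50 °C). Monovalent copper abstracts the bromine to give the same ring radical without acid or a stoichiometric oxidant, and divalent copper bromide oxidises the final captodative radical, so that loss of HBr delivers 13.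

Step 4. The β-quaternary aldehyde may form its enamine slowly, the catalyst may be trapped by the quinone methide, the selectivity may be low, or the periodinane may attack the free phenols. The fallback sets out from 6 (with 7 as the source of the nucleophile) and returns at 11. Saponification of 7 (LiOH, THF/H2O) gives 3,3-dimethylpent-4-enoic acid F2. Mixed-anhydride coupling (pivaloyl chloride, Et3N; then the nBuLi-derived lithium salt of (4S)-4-benzyl-1,3-oxazolidin-2-one) gives the N-acyl oxazolidinone F3. Its chlorotitanium enolate (TiCl4, iPr2NEt, CH2Cl2, −78 to 0 °C) is alkylated by quinone methide 9, which the Lewis acid releases from 6, on the face opposite the benzyl group. This gives the imide adduct F4 with the same S centre. DBU then closes the lactone onto the ortho-phenoxide and expels the auxiliary, which rejoins the route at 11 with no oxidation step.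

Step 5. The hindered aryl lactone may be deprotonated instead of attacked (enolate, then ketene by loss of phenoxide, which would racemise C3), or the reaction may stall at the hemiketal of the methyl ketone. The fallback sets out from 10 and returns at 12. The Dess–Martin oxidation of step 4 is left out and lactol 10 is isolated. MeMgBr/CeCl3 adds to its open hydroxy-aldehyde form to give the secondary alcohol F5. Dess–Martin periodinane oxidises this to the methyl ketone F6, and a second MeMgBr/CeCl3 addition to the ketone gives 12. No acyl substitution on an aryl ester is involved, so the ketene pathway is closed.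

**Further compounds**

F1 | step 6 | 6-bromo-3,5-dihydroxy-6-[(2S)-2-(2-hydroxypropan-2-yl)-3,3-dimethylpent-4-en-1-yl]-4-methyl-2-[(2R)-2-methylbutanoyl]cyclohexa-2,4-dien-1-one (both C6 epimers) | CC[C@@H](C)C(=O)C1=C(O)C(C)=C(O)C(Br)(C[C@H](C(C)(C)O)C(C)(C)C=C)C1=O
F2 | step 4 | 3,3-dimethylpent-4-enoic acid | C=CC(C)(C)CC(=O)O
F3 | step 4 | (4S)-4-benzyl-3-(3,3-dimethylpent-4-enoyl)-1,3-oxazolidin-2-one | C=CC(C)(C)CC(=O)N1[C@@H](Cc2ccccc2)COC1=O
F4 | step 4 | (4S)-4-benzyl-3-[(2S)-3,3-dimethyl-2-({2,4,6-trihydroxy-3-methyl-5-[(2R)-2-methylbutanoyl]phenyl}methyl)pent-4-enoyl]-1,3-oxazolidin-2-one | CC[C@@H](C)C(=O)c1c(O)c(C)c(O)c(C[C@@H](C(C)(C)C=C)C(=O)N2[C@@H](Cc3ccccc3)COC2=O)c1O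
F5 | step 5 | (2R)-1-{2,4,6-trihydroxy-3-[(2S)-2-(1-hydroxyethyl)-3,3-dimethylpent-4-en-1-yl]-5-methylphenyl}-2-methylbutan-1-one (both carbinol epimers) | CC[C@@H](C)C(=O)c1c(O)c(C)c(O)c(C[C@H](C(C)O)C(C)(C)C=C)c1O
F6 | step 5 | (2R)-1-{3-[(2S)-2-acetyl-3,3-dimethylpent-4-en-1-yl]-2,4,6-trihydroxy-5-methylphenyl}-2-methylbutan-1-one | CC[C@@H](C)C(=O)c1c(O)c(C)c(O)c(C[C@H](C(C)=O)C(C)(C)C=C)c1O
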